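Retrosynthesis: the anilide N–C15 bond is cut first (aminonaphthalene + dienoic acid), then C16=C17 and C18=C19 (two olefinations), C22–C23 (aldol), C28=C29 (alkene metathesis) together with the two C12–O ketal bonds (ketal of an anti-1,3-diol with methyl vinyl ketone), and C26–C27 (aldol with acrolein); the arene is cut by a Stobbe benzannulation and a Curtius C–N exchange.
Forward: the 1,3-dioxane (C25, C26, C27, O, C12, O) is made first, then the five-membered ring is closed at C28=C29 to give the 2,8-dioxabicyclo[3.2.1]octene; the chain grows C23→C19 by aldol/reduction and C19→C15 by olefination; the arene is attached by amidation and its ring A is oxidised to the quinone last.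
Enabling feature: in the dioxane chair the C24 branch and the C26 methyl are equatorial, so the C27 vinyl is axial; a C12 vinyl that is also axial lies 1,3-diaxial to it, and these are the two positions bridged by C28–C29 in the target (C13 methyl equatorial).
Stereochemistry: C24 and C20 come from the (R)- and (S)-Roche esters; C26/C27 from an Ipc-boron syn aldol (reagent control); C25 and C21 from hydroxyl-directed 1,3-anti reductions; C22/C23 from a ketone-controlled anti aldol; C12 by selection of the only ketal epimer able to cyclise; 16Z from a Still–Gennari olefination and 18E from a stabilised Wittig reaction.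

Key step: step 7

Remark: chain atoms are numbered from the amide carbonyl C15 through C16–C29 to ketal carbon C12 (methyl C13); arene positions follow the naphthoquinone (C1 and C4 carbonyls of ring A, N on C2; C5 carboxyl, C6 and C8 hydroxyls, C7 methyl on ring B); (+)-Ipc2BOTf is the triflate made from (−)-α-pinene and is assumed to be the enantiomer that gives the 2,4-anti syn adduct from the (R)-ketone.

Step 1
Reactants: 1 methyl (R)-3-hydroxy-2-methylpropanoate
Product: 2 methyl (R)-3-(benzyloxy)-2-methylpropanoate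
Conditions: benzyl 2,2,2-trichloroacetimidate, TfOH (cat.), CH2Cl2/cyclohexane, 0 °C to rt
Reagents that add atoms: benzyl 2,2,2-trichloroacetimidate ClC(Cl)(Cl)C(=N)OCc1ccccc1
Why: Acid-catalysed O-benzylation by the trichloroacetimidate needs no base, so the enolisable stereocentre (future C24) should not epimerise.

Step 2
Reactants: 2 methyl (R)-3-(benzyloxy)-2-methylpropanoate
Product: 3 (R)-3-(benzyloxy)-N-methoxy-N,2-dimethylpropanamide
Conditions: MeNH(OMe)·HCl, i-PrMgCl, THF, −20 °C
Reagents that add atoms: N,O-dimethylhydroxylamine hydrochloride CNOC.Cl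
Why: Weinreb amide formation by aminolysis of the ester with the chloromagnesium amide is fast at low temperature and should leave the α-stereocentre intact.

Step 3
Reactants: 3 (R)-3-(benzyloxy)-N-methoxy-N,2-dimethylpropanamide
Product: 4 (R)-1-(benzyloxy)-2-methylpentan-3-one
Conditions: EtMgBr, THF, 0 °C; aq. NH4Cl
Reagents that add atoms: ethylmagnesium bromide CC[Mg]Br
Why: Weinreb ketone synthesis, in which the chelated tetrahedral adduct collapses only on work-up so that a single ethyl group (C26 and its methyl) is added.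

Step 4
Reactants: 4 (R)-1-(benzyloxy)-2-methylpentan-3-one; 5 acrolein
Product: 6 (2R,4R,5S)-1-(benzyloxy)-5-hydroxy-2,4-dimethylhept-6-en-3-one
Conditions: (+)-Ipc2BOTf, i-Pr2NEt, CH2Cl2, −78 °C; 5, −78 to −20 °C; then MeOH, pH 7 buffer, H2O2, 0 °C
Reagents that add atoms: none
Why: Boron aldol reaction through a Zimmerman–Traxler chair, in which the Z-enol borinate gives the C26/C27 syn relationship and the (+)-Ipc ligands are expected to direct attack to the re face of acrolein, so that C26 (R) and C27 (S) are set anti to the C24 methyl by reagent control over the weak bias of the ketone.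

Step 5
Reactants: 6 (2R,4R,5S)-1-(benzyloxy)-5-hydroxy-2,4-dimethylhept-6-en-3-one
Product: 7 (2R,3S,4R,5S)-1-(benzyloxy)-2,4-dimethylhept-6-ene-3,5-diol
Conditions: Me4NBH(OAc)3, MeCN/AcOH, −30 °C; aq. KNaC4H4O6 work-up
Reagents that add atoms: none
Why: Evans–Saksena reduction, in which the C27 hydroxyl exchanges onto boron and hydride is delivered intramolecularly through a chair to give the 1,3-anti diol, setting C25 (S).

Step 6
Reactants: 7 (2R,3S,4R,5S)-1-(benzyloxy)-2,4-dimethylhept-6-ene-3,5-diol; 8 methyl vinyl ketone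
Product: 10 (2S,4S,5R,6S)-4-[(2R)-1-(benzyloxy)propan-2-yl]-2,6-diethenyl-2,5-dimethyl-1,3-dioxane, via bis(trimethylsilyl) ether 9 (not isolated)
Conditions: HN(SiMe3)2, TMSOTf (cat.), CH2Cl2, rt; evaporate; 8, TMSOTf (cat.), CH2Cl2, −78 to −40 °C; pyridine quench
Reagents that add atoms: none
Why: Noyori ketalisation, in which silyl-activated methyl vinyl ketone is attacked at the carbonyl carbon by both silyl ether oxygens with loss of hexamethyldisiloxane and the aprotic low-temperature conditions suppress conjugate addition; C12 should form as both epimers, the (2S) epimer 10 (vinyl cis to the C27 vinyl) being separated and the other re-equilibrated with catalytic TMSOTf through the vinyl-stabilised oxocarbenium ion.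

Step 7
Reactants: 10 (2S,4S,5R,6S)-4-[(2R)-1-(benzyloxy)propan-2-yl]-2,6-diethenyl-2,5-dimethyl-1,3-dioxane
Product: 11 (1S,3S,4R,5S)-3-[(2R)-1-(benzyloxy)propan-2-yl]-1,4-dimethyl-2,8-dioxabicyclo[3.2.1]oct-6-ene
Conditions: second-generation Grubbs catalyst RuCl2(=CHPh)(H2IMes)(PCy3) (cat.), CH2Cl2 (high dilution), 40 °C, argon sparge
Reagents that add atoms: none
Why: The ruthenium carbene should load onto the less hindered C27 vinyl group, add across the vinyl group on ketal carbon C12 to a ruthenacyclobutane and cyclorevert, releasing ethylene and forming C28=C29. The closest known reactions are ring-closing metathesis of ketal-tethered dienes to bridged bicyclic ketals and of cis-2,6-divinyl piperidines and tetrahydropyrans to bicyclo[3.2.1]oct-6-enes. The ring closed is the five-membered 2,5-dihydrofuran (C12, C29, C28, C27, O), formed by alkene metathesis between two vinyl groups held 1,3-diaxial on the dioxane chair, which gives the 2,8-dioxabicyclo[3.2.1]oct-6-ene. No carbon stereocentre is created in the bond-forming event; C12 ends as S because only the ketal epimer whose vinyl group is cis to the C27 vinyl group can reach the diaxial geometry, the other epimer being unable to cyclise. The step needs ring closure to win over cross-metathesis and over re-opening of the strained alkene by ethylene, which high dilution, the equatorial C24 branch and C26 methyl that hold the C27 vinyl axial, and continuous removal of ethylene should secure.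

Step 8
Reactants: 11 (1S,3S,4R,5S)-3-[(2R)-1-(benzyloxy)propan-2-yl]-1,4-dimethyl-2,8-dioxabicyclo[3.2.1]oct-6-ene
Product: 12 (2R)-2-[(1S,3S,4R,5S)-1,4-dimethyl-2,8-dioxabicyclo[3.2.1]octan-3-yl]propan-1-ol
Conditions: H2 (1 atm), Pd/C, EtOH, rt
Reagents that add atoms: none
Why: Heterogeneous hydrogenation should saturate the strained C28=C29 alkene quickly and then hydrogenolyse the benzyl ether, no stereocentre being involved.

Step 9
Reactants: 12 (2R)-2-[(1S,3S,4R,5S)-1,4-dimethyl-2,8-dioxabicyclo[3.2.1]octan-3-yl]propan-1-ol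
Product: 13 (2S)-2-[(1S,3R,4R,5S)-1,4-dimethyl-2,8-dioxabicyclo[3.2.1]octan-3-yl]propanal
Conditions: TEMPO (cat.), PhI(OAc)2, CH2Cl2, rt
Reagents that add atoms: none
Why: Oxoammonium-mediated oxidation of the primary alcohol runs under near-neutral conditions, so the epimerisable C24 aldehyde (used without chromatography) should keep its configuration; the changed descriptors reflect CIP priorities only.

Step 10
Reactants: 14 methyl (S)-3-hydroxy-2-methylpropanoate
Product: 15 methyl (S)-3-(benzyloxy)-2-methylpropanoate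
Conditions: benzyl 2,2,2-trichloroacetimidate, TfOH (cat.), CH2Cl2/cyclohexane, 0 °C to rt
Reagents that add atoms: benzyl 2,2,2-trichloroacetimidate ClC(Cl)(Cl)C(=N)OCc1ccccc1
Why: Acid-catalysed imidate benzylation as in step 1, without epimerisation of the future C20 centre.

Step 11
Reactants: 15 methyl (S)-3-(benzyloxy)-2-methylpropanoate
Product: 16 (S)-3-(benzyloxy)-N-methoxy-N,2-dimethylpropanamide
Conditions: MeNH(OMe)·HCl, i-PrMgCl, THF, −20 °C
Reagents that add atoms: N,O-dimethylhydroxylamine hydrochloride CNOC.Cl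
Why: Weinreb amide formation from the ester with the magnesium amide, as in step 2.

Step 12
Reactants: 16 (S)-3-(benzyloxy)-N-methoxy-N,2-dimethylpropanamide
Product: 17 (S)-1-(benzyloxy)-2-methylpentan-3-one
Conditions: EtMgBr, THF, 0 °C; aq. NH4Cl
Reagents that add atoms: ethylmagnesium bromide CC[Mg]Br
Why: Weinreb ketone synthesis as in step 3, the ethyl group supplying C22 and its methyl.

Step 13
Reactants: 17 (S)-1-(benzyloxy)-2-methylpentan-3-one; 13 (2S)-2-[(1S,3R,4R,5S)-1,4-dimethyl-2,8-dioxabicyclo[3.2.1]octan-3-yl]propanal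
Product: 18 (2S,4S,5S,6R)-1-(benzyloxy)-5-hydroxy-2,4-dimethyl-6-[(1S,3S,4R,5S)-1,4-dimethyl-2,8-dioxabicyclo[3.2.1]octan-3-yl]heptan-3-one
Conditions: (c-C6H11)2BCl, Et3N, Et2O, 0 °C; 13, −78 to −20 °C; then MeOH, pH 7 buffer, H2O2, 0 °C
Reagents that add atoms: none
Why: Boron aldol reaction of the E-enol borinate through a chair gives the C22/C23 anti relationship, and the C20 stereocentre of the ketone (allylic strain minimised, benzyl ether oxygen turned toward the aldehyde) should set C22 anti to the C20 methyl; this bias has to override the Felkin preference of aldehyde 13 to give the C23/C24 anti arrangement.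

Step 14
Reactants: 18 (2S,4S,5S,6R)-1-(benzyloxy)-5-hydroxy-2,4-dimethyl-6-[(1S,3S,4R,5S)-1,4-dimethyl-2,8-dioxabicyclo[3.2.1]octan-3-yl]heptan-3-one
Product: 19 (2S,3S,4R,5R,6R)-1-(benzyloxy)-2,4-dimethyl-6-[(1S,3S,4R,5S)-1,4-dimethyl-2,8-dioxabicyclo[3.2.1]octan-3-yl]heptane-3,5-diol
Conditions: Me4NBH(OAc)3, MeCN/AcOH, −30 °C; aq. KNaC4H4O6 work-up
Reagents that add atoms: none
Why: Evans–Saksena reduction with intramolecular hydride delivery from the boron bound to the C23 hydroxyl gives the 1,3-anti diol and sets C21 (S).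

Step 15
Reactants: 19 (2S,3S,4R,5R,6R)-1-(benzyloxy)-2,4-dimethyl-6-[(1S,3S,4R,5S)-1,4-dimethyl-2,8-dioxabicyclo[3.2.1]octan-3-yl]heptane-3,5-diol
Product: 20 acetonide of 19 across O21 and O23 (2,2-dimethyl-1,3-dioxane; C19 benzyl ether; stereocentres as in 19)
Conditions: 2,2-dimethoxypropane, PPTS, CH2Cl2, rt
Reagents that add atoms: 2,2-dimethoxypropane COC(C)(C)OC
Why: Acid-catalysed transketalisation protects the anti-1,3-diol as one isopropylidene group, while the bicyclic ketal, already the thermodynamic form, should not exchange.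

Step 16
Reactants: 20 acetonide of 19 (C19 benzyl ether)
Product: 21 C19 primary alcohol of the C19–C29 segment (O21,O23-acetonide)
Conditions: H2 (1 atm), Pd/C, EtOAc, rt
Reagents that add atoms: none
Why: Hydrogenolysis of the benzyl ether under neutral conditions leaves both ketals untouched.

Step 17
Reactants: 21 C19 primary alcohol (O21,O23-acetonide)
Product: 22 C19 aldehyde of the C19–C29 segment (O21,O23-acetonide)
Conditions: TEMPO (cat.), PhI(OAc)2, CH2Cl2, rt
Reagents that add atoms: none
Why: Near-neutral oxoammonium oxidation gives the α-branched aldehyde without epimerising C20.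

Step 18
Reactants: 22 C19 aldehyde (O21,O23-acetonide)
Product: 23 (E)-enal of the C17–C29 segment (C17 aldehyde, C18=C19 E, O21,O23-acetonide)
Conditions: Ph3P=CHCHO, toluene, 80 °C
Reagents that add atoms: (triphenylphosphoranylidene)acetaldehyde O=CC=P(c1ccccc1)(c1ccccc1)c1ccccc1
Why: Wittig reaction of a stabilised ylide gives the E-alkene (C18=C19) under non-basic conditions that should not epimerise C20.

Step 19
Reactants: 23 (E)-enal of the C17–C29 segment
Product: 24 methyl (2Z,4E)-2-methyldienoate of the C15–C29 segment (O21,O23-acetonide)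
Conditions: (CF3CH2O)2P(O)CH(CH3)CO2CH3, KN(SiMe3)2, 18-crown-6, THF, −78 °C
Reagents that add atoms: methyl 2-[bis(2,2,2-trifluoroethoxy)phosphoryl]propanoate COC(=O)C(C)P(=O)(OCC(F)(F)F)OCC(F)(F)F
Why: Still–Gennari olefination, in which fast irreversible elimination from the trifluoroethyl phosphonate adduct with a dissociated potassium counter-ion gives the Z-trisubstituted C16=C17 alkene.

Step 20
Reactants: 24 methyl (2Z,4E)-2-methyldienoate of the C15–C29 segment
Product: 25 (2Z,4E)-2-methyldienoic acid of the C15–C29 segment (O21,O23-acetonide)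
Conditions: LiOH, THF/MeOH/H2O, rt to 35 °C; then 1 M HCl to pH 4
Reagents that add atoms: lithium hydroxide [Li+].[OH-]
Why: Saponification of the methyl ester, to which both ketals and the diene geometry should be stable.

Step 21
Reactants: 26 2,4-dihydroxy-3-methylbenzaldehyde
Product: 27 2,4-bis(allyloxy)-3-methylbenzaldehyde
Conditions: allyl bromide, K2CO3, DMF, 60 °C
Reagents that add atoms: allyl bromide C=CCBr
Why: Williamson etherification of both phenols gives the ring B oxygens (future O6 and O8) protecting groups that survive the annulation and are removable with palladium at the end.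

Step 22
Reactants: 27 2,4-bis(allyloxy)-3-methylbenzaldehyde; 28 dimethyl succinate
Product: 29 (E)-4-[2,4-bis(allyloxy)-3-methylphenyl]-3-(methoxycarbonyl)but-3-enoic acid
Conditions: NaOMe, MeOH, reflux; then aq. HCl
Reagents that add atoms: none
Why: Stobbe condensation, in which the aldol adduct lactonises onto the distal ester and eliminative ring opening gives the half-ester with the aryl group cis to the CH2CO2H arm.

Step 23
Reactants: 29 (E)-4-[2,4-bis(allyloxy)-3-methylphenyl]-3-(methoxycarbonyl)but-3-enoic acid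
Product: 30 methyl 4-acetoxy-6,8-bis(allyloxy)-7-methyl-2-naphthoate
Conditions: Ac2O, NaOAc, 140 °C
Reagents that add atoms: acetic anhydride CC(=O)OC(C)=O
Why: The mixed anhydride undergoes intramolecular Friedel–Crafts acylation at the only free ortho position, and the naphthol formed is acetylated, which builds ring A with O4 and the C2 ester in place.

Step 24
Reactants: 30 methyl 4-acetoxy-6,8-bis(allyloxy)-7-methyl-2-naphthoate
Product: 31 methyl 4-acetoxy-6,8-bis(allyloxy)-5-formyl-7-methyl-2-naphthoate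
Conditions: POCl3, DMF, 0 to 70 °C; then aq. NaOAc
Reagents that add atoms: N,N-dimethylformamide CN(C)C=O; water O
Why: Vilsmeier–Haack formylation should go to C5, the only position ortho and para to the two allyloxy groups, ring A being deactivated by its ester and acetoxy groups.

Step 25
Reactants: 31 methyl 4-acetoxy-6,8-bis(allyloxy)-5-formyl-7-methyl-2-naphthoate
Product: 32 8-acetoxy-2,4-bis(allyloxy)-6-(methoxycarbonyl)-3-methyl-1-naphthoic acid
Conditions: NaClO2, NaH2PO4, 2-methyl-2-butene, t-BuOH/THF/H2O, rt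
Reagents that add atoms: sodium chlorite [Na+].[O-]Cl=O
Why: Pinnick oxidation converts the hindered aryl aldehyde into the C5 acid while the alkene scavenger removes hypochlorous acid and so protects the allyl ethers.

Step 26
Reactants: 32 8-acetoxy-2,4-bis(allyloxy)-6-(methoxycarbonyl)-3-methyl-1-naphthoic acid
Product: 34 1-allyl 6-methyl 2,4,8-tris(allyloxy)-3-methylnaphthalene-1,6-dicarboxylate, via hydroxy acid dipotassium salt 33 (not isolated)
Conditions: K2CO3, MeOH, rt; evaporate; allyl bromide, K2CO3, DMF, 50 °C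
Reagents that add atoms: allyl bromide C=CCBr
Why: Methanolysis removes the aryl acetate, and alkylation of the resulting phenoxide and of the hindered carboxylate puts allyl groups on O4 and on the C5 acid, carboxylate alkylation being insensitive to the flanking substituents.

Step 27
Reactants: 34 1-allyl 6-methyl 2,4,8-tris(allyloxy)-3-methylnaphthalene-1,6-dicarboxylate
Product: 35 4,6,8-tris(allyloxy)-5-[(allyloxy)carbonyl]-7-methyl-2-naphthoic acid
Conditions: LiOH, THF/H2O, rt; then 1 M HCl
Reagents that add atoms: lithium hydroxide [Li+].[OH-]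
Why: Saponification should be selective for the unhindered C2 methyl ester, because the C5 allyl ester is shielded by the peri O4 and ortho O6 substituents.

Step 28
Reactants: 35 4,6,8-tris(allyloxy)-5-[(allyloxy)carbonyl]-7-methyl-2-naphthoic acid
Product: 38 allyl 6-amino-2,4,8-tris(allyloxy)-3-methyl-1-naphthoate, via acyl azide 36 (not isolated), via isocyanate 37 (not isolated)
Conditions: (PhO)2P(O)N3, Et3N, toluene, rt then 90 °C; then 2 M HCl, THF, 60 °C; NaHCO3
Reagents that add atoms: diphenylphosphoryl azide [N-]=[N+]=NP(=O)(Oc1ccccc1)Oc1ccccc1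
Why: Curtius rearrangement moves the aryl group from carbon to nitrogen with retention of the ring position, and acid hydrolysis of the isocyanate (the amine protonated, so no urea) places the nitrogen on C2.

Step 29
Reactants: 25 (2Z,4E)-2-methyldienoic acid of the C15–C29 segment; 38 allyl 6-amino-2,4,8-tris(allyloxy)-3-methyl-1-naphthoate
Product: 40 anilide joining C15 to the C2 nitrogen (O21,O23-acetonide; three allyl ethers and the allyl ester retained), via acid chloride 39 (not isolated)
Conditions: 1-chloro-N,N,2-trimethylprop-1-en-1-amine, CH2Cl2, 0 °C; then 38, pyridine, 0 °C to rt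
Reagents that add atoms: none
Why: Amide formation through the acid chloride made under neutral conditions with the Ghosez reagent avoids the acids and nucleophilic catalysts that could isomerise the 16Z alkene, and the unhindered electron-rich naphthylamine is acylated at nitrogen.

Step 30
Reactants: 40 anilide (O21,O23-acetonide; allyl-protected)
Product: 41 21,23-diol anilide (three allyl ethers and the allyl ester retained)
Conditions: PPTS, MeOH, 40 °C
Reagents that add atoms: none
Why: Acid-catalysed methanolysis removes the twist-boat anti-acetonide, whereas the bicyclic ketal, the thermodynamic form of its keto diol, should persist.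

Step 31
Reactants: 41 21,23-diol anilide (allyl-protected)
Product: 42 N-acyl 2-amino-4,6,8-trihydroxy-7-methylnaphthalene-5-carboxylic acid (chain as in the target, ring A not yet oxidised)
Conditions: Pd(PPh3)4 (cat.), morpholine, THF, rt, argon
Reagents that add atoms: none
Why: Tsuji–Trost deallylation, in which the palladium catalyst ionises the three aryl allyl ethers and the allyl ester to π-allyl complexes that morpholine captures, so the phenols and the acid are freed without touching the dienamide or the ketal; 42 is kept under argon and used at once.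

Step 32
Reactants: 42 N-acyl 2-amino-4,6,8-trihydroxy-7-methylnaphthalene-5-carboxylic acid
Product: 43 rifsaliniketal
Conditions: Fremy's salt (KSO3)2NO, KH2PO4 buffer (pH 7), acetone/H2O, 0 °C
Reagents that add atoms: Fremy's salt (dipotassium nitrosodisulfonate) [K+].[K+].[O]N(S(=O)(=O)[O-])S(=O)(=O)[O-]
Why: Teuber oxidation, in which the nitrosodisulfonate radical abstracts the hydrogen of the C4 hydroxyl (the only phenol with a free para position) and a second equivalent delivers oxygen to C1, giving the ring A 1,4-quinone; the ring B phenols have blocked ortho and para positions, and the neutral buffer keeps the C5 carboxylate from lactonising onto the peri hydroxyl.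

Compound list
1 | methyl (R)-3-hydroxy-2-methylpropanoate | OC[C@@H](C)C(=O)OC | starting material
2 | methyl (R)-3-(benzyloxy)-2-methylpropanoate | c1ccccc1COC[C@@H](C)C(=O)OC | intermediate
3 | (R)-3-(benzyloxy)-N-methoxy-N,2-dimethylpropanamide | c1ccccc1COC[C@@H](C)C(=O)N(C)OC | intermediate
4 | (R)-1-(benzyloxy)-2-methylpentan-3-one | c1ccccc1COC[C@@H](C)C(=O)CC | intermediate
5 | acrolein | C=CC=O | starting material
6 | (2R,4R,5S)-1-(benzyloxy)-5-hydroxy-2,4-dimethylhept-6-en-3-one | c1ccccc1COC[C@@H](C)C(=O)[C@H](C)[C@@H](O)C=C | intermediate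
7 | (2R,3S,4R,5S)-1-(benzyloxy)-2,4-dimethylhept-6-ene-3,5-diol | c1ccccc1COC[C@@H](C)[C@H](O)[C@H](C)[C@@H](O)C=C | intermediate
8 | methyl vinyl ketone | CC(=O)C=C | starting material
9 | bis(trimethylsilyl) ether of 7 | c1ccccc1COC[C@@H](C)[C@H](O[Si](C)(C)C)[C@H](C)[C@@H](O[Si](C)(C)C)C=C | intermediate
10 | (2S,4S,5R,6S)-4-[(2R)-1-(benzyloxy)propan-2-yl]-2,6-diethenyl-2,5-dimethyl-1,3-dioxane | c1ccccc1COC[C@@H](C)[C@@H]2O[C@@](C)(C=C)O[C@@H](C=C)[C@H]2C | intermediate
11 | (1S,3S,4R,5S)-3-[(2R)-1-(benzyloxy)propan-2-yl]-1,4-dimethyl-2,8-dioxabicyclo[3.2.1]oct-6-ene | c1ccccc1COC[C@@H](C)[C@@H]2O[C@@]3(C)C=C[C@H](O3)[C@H]2C | intermediate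
12 | (2R)-2-[(1S,3S,4R,5S)-1,4-dimethyl-2,8-dioxabicyclo[3.2.1]octan-3-yl]propan-1-ol | OC[C@@H](C)[C@@H]1O[C@@]2(C)CC[C@H](O2)[C@H]1C | intermediate
13 | (2S)-2-[(1S,3R,4R,5S)-1,4-dimethyl-2,8-dioxabicyclo[3.2.1]octan-3-yl]propanal | O=C[C@@H](C)[C@@H]1O[C@@]2(C)CC[C@H](O2)[C@H]1C | intermediate
14 | methyl (S)-3-hydroxy-2-methylpropanoate | OC[C@H](C)C(=O)OC | starting material
15 | methyl (S)-3-(benzyloxy)-2-methylpropanoate | c1ccccc1COC[C@H](C)C(=O)OC | intermediate
16 | (S)-3-(benzyloxy)-N-methoxy-N,2-dimethylpropanamide | c1ccccc1COC[C@H](C)C(=O)N(C)OC | intermediate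
17 | (S)-1-(benzyloxy)-2-methylpentan-3-one | c1ccccc1COC[C@H](C)C(=O)CC | intermediate
18 | (2S,4S,5S,6R)-1-(benzyloxy)-5-hydroxy-2,4-dimethyl-6-[(1S,3S,4R,5S)-1,4-dimethyl-2,8-dioxabicyclo[3.2.1]octan-3-yl]heptan-3-one | c1ccccc1COC[C@H](C)C(=O)[C@@H](C)[C@@H](O)[C@@H](C)[C@@H]1O[C@@]2(C)CC[C@H](O2)[C@H]1C | intermediate
19 | (2S,3S,4R,5R,6R)-1-(benzyloxy)-2,4-dimethyl-6-[(1S,3S,4R,5S)-1,4-dimethyl-2,8-dioxabicyclo[3.2.1]octan-3-yl]heptane-3,5-diol | c1ccccc1COC[C@H](C)[C@H](O)[C@@H](C)[C@@H](O)[C@@H](C)[C@@H]1O[C@@]2(C)CC[C@H](O2)[C@H]1C | intermediate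
20 | O21,O23-acetonide of 19 (C19 benzyl ether) | c1ccccc1COC[C@H](C)[C@H](O3)[C@@H](C)[C@@H](OC3(C)C)[C@@H](C)[C@@H]1O[C@@]2(C)CC[C@H](O2)[C@H]1C | intermediate
21 | C19 primary alcohol of the C19–C29 segment (O21,O23-acetonide) | OC[C@H](C)[C@H](O3)[C@@H](C)[C@@H](OC3(C)C)[C@@H](C)[C@@H]1O[C@@]2(C)CC[C@H](O2)[C@H]1C | intermediate
22 | C19 aldehyde of the C19–C29 segment (O21,O23-acetonide) | O=C[C@H](C)[C@H](O3)[C@@H](C)[C@@H](OC3(C)C)[C@@H](C)[C@@H]1O[C@@]2(C)CC[C@H](O2)[C@H]1C | intermediate
23 | (E)-enal of the C17–C29 segment (O21,O23-acetonide) | O=C/C=C/[C@H](C)[C@H](O3)[C@@H](C)[C@@H](OC3(C)C)[C@@H](C)[C@@H]1O[C@@]2(C)CC[C@H](O2)[C@H]1C | intermediate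
24 | methyl (2Z,4E)-2-methyldienoate of the C15–C29 segment (O21,O23-acetonide) | C/C(=C/C=C/[C@H](C)[C@H](O3)[C@@H](C)[C@@H](OC3(C)C)[C@@H](C)[C@@H]1O[C@@]2(C)CC[C@H](O2)[C@H]1C)C(=O)OC | intermediate
25 | (2Z,4E)-2-methyldienoic acid of the C15–C29 segment (O21,O23-acetonide) | C/C(=C/C=C/[C@H](C)[C@H](O3)[C@@H](C)[C@@H](OC3(C)C)[C@@H](C)[C@@H]1O[C@@]2(C)CC[C@H](O2)[C@H]1C)C(=O)O | intermediate
26 | 2,4-dihydroxy-3-methylbenzaldehyde | O=Cc1ccc(O)c(C)c1O | starting material
27 | 2,4-bis(allyloxy)-3-methylbenzaldehyde | O=Cc1ccc(OCC=C)c(C)c1OCC=C | intermediate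
28 | dimethyl succinate | COC(=O)CCC(=O)OC | starting material
29 | (E)-4-[2,4-bis(allyloxy)-3-methylphenyl]-3-(methoxycarbonyl)but-3-enoic acid | OC(=O)C/C(=C\c1ccc(OCC=C)c(C)c1OCC=C)C(=O)OC | intermediate
30 | methyl 4-acetoxy-6,8-bis(allyloxy)-7-methyl-2-naphthoate | COC(=O)c1cc(OC(C)=O)c2cc(OCC=C)c(C)c(OCC=C)c2c1 | intermediate
31 | methyl 4-acetoxy-6,8-bis(allyloxy)-5-formyl-7-methyl-2-naphthoate | COC(=O)c1cc(OC(C)=O)c2c(C=O)c(OCC=C)c(C)c(OCC=C)c2c1 | intermediate
32 | 8-acetoxy-2,4-bis(allyloxy)-6-(methoxycarbonyl)-3-methyl-1-naphthoic acid | COC(=O)c1cc(OC(C)=O)c2c(C(=O)O)c(OCC=C)c(C)c(OCC=C)c2c1 | intermediate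
33 | dipotassium salt of 2,4-bis(allyloxy)-8-hydroxy-6-(methoxycarbonyl)-3-methyl-1-naphthoic acid | COC(=O)c1cc([O-])c2c(C(=O)[O-])c(OCC=C)c(C)c(OCC=C)c2c1.[K+].[K+] | intermediate
34 | 1-allyl 6-methyl 2,4,8-tris(allyloxy)-3-methylnaphthalene-1,6-dicarboxylate | COC(=O)c1cc(OCC=C)c2c(C(=O)OCC=C)c(OCC=C)c(C)c(OCC=C)c2c1 | intermediate
35 | 4,6,8-tris(allyloxy)-5-[(allyloxy)carbonyl]-7-methyl-2-naphthoic acid | OC(=O)c1cc(OCC=C)c2c(C(=O)OCC=C)c(OCC=C)c(C)c(OCC=C)c2c1 | intermediate
36 | acyl azide of 35 | [N-]=[N+]=NC(=O)c1cc(OCC=C)c2c(C(=O)OCC=C)c(OCC=C)c(C)c(OCC=C)c2c1 | intermediate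
37 | allyl 2,4,8-tris(allyloxy)-6-isocyanato-3-methyl-1-naphthoate | O=C=Nc1cc(OCC=C)c2c(C(=O)OCC=C)c(OCC=C)c(C)c(OCC=C)c2c1 | intermediate
38 | allyl 6-amino-2,4,8-tris(allyloxy)-3-methyl-1-naphthoate | Nc1cc(OCC=C)c2c(C(=O)OCC=C)c(OCC=C)c(C)c(OCC=C)c2c1 | intermediate
39 | acid chloride of 25 | C/C(=C/C=C/[C@H](C)[C@H](O3)[C@@H](C)[C@@H](OC3(C)C)[C@@H](C)[C@@H]1O[C@@]2(C)CC[C@H](O2)[C@H]1C)C(=O)Cl | intermediate
40 | anilide of 25 and 38 (O21,O23-acetonide; three allyl ethers, allyl ester) | C/C(=C/C=C/[C@H](C)[C@H](O3)[C@@H](C)[C@@H](OC3(C)C)[C@@H](C)[C@@H]1O[C@@]2(C)CC[C@H](O2)[C@H]1C)C(=O)Nc1cc(OCC=C)c2c(C(=O)OCC=C)c(OCC=C)c(C)c(OCC=C)c2c1 | intermediate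
41 | 21,23-diol anilide (three allyl ethers, allyl ester) | C/C(=C/C=C/[C@H](C)[C@H](O)[C@@H](C)[C@@H](O)[C@@H](C)[C@@H]1O[C@@]2(C)CC[C@H](O2)[C@H]1C)C(=O)Nc1cc(OCC=C)c2c(C(=O)OCC=C)c(OCC=C)c(C)c(OCC=C)c2c1 | intermediate
42 | N-acyl 2-amino-4,6,8-trihydroxy-7-methylnaphthalene-5-carboxylic acid (ring A not yet oxidised) | C/C(=C/C=C/[C@H](C)[C@H](O)[C@@H](C)[C@@H](O)[C@@H](C)[C@@H]1O[C@@]2(C)CC[C@H](O2)[C@H]1C)C(=O)Nc1cc(O)c2c(C(=O)O)c(O)c(C)c(O)c2c1 | intermediate
43 | rifsaliniketal | C/C(=C/C=C/[C@H](C)[C@H](O)[C@@H](C)[C@@H](O)[C@@H](C)[C@@H]1O[C@@]2(C)CC[C@H](O2)[C@H]1C)C(=O)NC1=CC(=O)c2c(C(=O)O)c(O)c(C)c(O)c2C1=O | target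

Total step count: 32. Longest linear sequence: 21 steps (steps 1–9, 13–20 and 29–32).

Steps most likely to fail

Step 7. The closure forms a strained bridged alkene that ethylene can re-open, only one C12 epimer of the ketal can react, and cross-metathesis may compete. Fallback: the two bridge carbons are attached by cross-metathesis before the ketal is made, and the ketal is closed thermodynamically. Setting out from diol 7, cross-metathesis with methyl vinyl ketone 8 (second-generation Hoveyda–Grubbs catalyst RuCl2(=CH-C6H4-2-O-i-Pr)(H2IMes), CH2Cl2, 40 °C) should give the (E)-enone diol F1. Hydrogenation over Pd/C saturates the alkene and removes the benzyl group to give the keto triol F2. PPTS in CH2Cl2 then closes the five- and six-membered rings of the ketal under thermodynamic control, and the route is rejoined at alcohol 12.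

Step 4. Reagent control of the enolate face may be insufficient, so the 2,4-syn diastereomer may be formed alongside 6. Fallback: a substrate-controlled anti aldol followed by redox correction of C27. From ketone 4 and acrolein 5, the E-enol borinate ((c-C6H11)2BCl, Et3N) should give the anti,anti adduct F3, the C27 epimer of 6. Syn-reduction (Et2BOMe, NaBH4, THF/MeOH, −78 °C) gives the diol F4 with C25 correct. MnO2 oxidises only the allylic C27 alcohol to the hydroxy enone F5. Me4NBH(OAc)3, directed by the C25 hydroxyl, re-forms C27 in the 1,3-anti sense, and the route is rejoined at diol 7.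

Step 13. The double stereodifferentiation is mismatched: the Felkin preference of aldehyde 13 opposes the facial bias of the ketone and may erode selectivity at C23. Fallback: the roles of the partners are exchanged so that all control elements cooperate. From aldehyde 13, EtMgBr gives the carbinol F6 (mixture of carbinol epimers), and Dess–Martin oxidation gives the ethyl ketone F7. Ester 15 is reduced with i-Bu2AlH at −78 °C to the aldehyde F8. The Z-enolate of F7 formed with Sn(OTf)2 and Et3N should add to F8 to give the syn,syn adduct F9 (C21 hydroxyl, C23 ketone), the C24 centre of the ketone and the anti-Felkin preference of Z-enolates acting together. Me4NBH(OAc)3 then sets C23 anti to C21, and the route is rejoined at diol 19.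

Further compounds
F1 | step 7 | (3E,5S,6R,7S,8R)-9-(benzyloxy)-5,7-dihydroxy-6,8-dimethylnon-3-en-2-one | c1ccccc1COC[C@@H](C)[C@H](O)[C@H](C)[C@@H](O)/C=C/C(C)=O
F2 | step 7 | (5S,6R,7S,8R)-5,7,9-trihydroxy-6,8-dimethylnonan-2-one | OC[C@@H](C)[C@H](O)[C@H](C)[C@@H](O)CCC(C)=O
F3 | step 4 | (2R,4R,5R)-1-(benzyloxy)-5-hydroxy-2,4-dimethylhept-6-en-3-one | c1ccccc1COC[C@@H](C)C(=O)[C@H](C)[C@H](O)C=C
F4 | step 4 | (2R,3S,4R,5R)-1-(benzyloxy)-2,4-dimethylhept-6-ene-3,5-diol | c1ccccc1COC[C@@H](C)[C@H](O)[C@H](C)[C@H](O)C=C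
F5 | step 4 | (4S,5S,6R)-7-(benzyloxy)-5-hydroxy-4,6-dimethylhept-1-en-3-one | c1ccccc1COC[C@@H](C)[C@H](O)[C@H](C)C(=O)C=C
F6 | step 13 | (2R)-2-[(1S,3S,4R,5S)-1,4-dimethyl-2,8-dioxabicyclo[3.2.1]octan-3-yl]pentan-3-ol (carbinol epimers) | CCC(O)[C@@H](C)[C@@H]1O[C@@]2(C)CC[C@H](O2)[C@H]1C
F7 | step 13 | (2S)-2-[(1S,3R,4R,5S)-1,4-dimethyl-2,8-dioxabicyclo[3.2.1]octan-3-yl]pentan-3-one | CCC(=O)[C@@H](C)[C@@H]1O[C@@]2(C)CC[C@H](O2)[C@H]1C
F8 | step 13 | (S)-3-(benzyloxy)-2-methylpropanal | c1ccccc1COC[C@H](C)C=O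
F9 | step 13 | syn,syn aldol adduct: C19 benzyl ether with C21 hydroxyl and C23 ketone, bicyclic ketal on C24 | c1ccccc1COC[C@H](C)[C@H](O)[C@@H](C)C(=O)[C@@H](C)[C@@H]1O[C@@]2(C)CC[C@H](O2)[C@H]1C
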